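The data are simulated with constants of no real substance, and the scatter is random.

| flask | Z | Q | time |
|---|---|---|---|
| Wednesday's | 0.120 M | 0.00360 M |  |
| Thursday's | 0.0720 M | 0.00360 M |  |
| Sunday's | 0.120 M | 0.0110 M |  |
| Saturday's | 0.360 M | 0.00360 M |  |
| Monday's | 0.360 M | 0.00360 M | 75 min |

| run | time / min | [Z] / M |
|---|---|---|
| Wednesday's run | 3.0 | 0.1140 |
| Wednesday's run | 4.8 | 0.1120 |
| Wednesday's run | 7.5 | 0.1070 |
| Wednesday's run | 12 | 0.0995 |
| Wednesday's run | 19 | 0.0881 |
| Wednesday's run | 30 | 0.0725 |
| Wednesday's run | 47 | 0.0534 |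
| Wednesday's run | 75 | 0.0335 |
| Thursday's run | 3.0 | 0.0682 |
| Thursday's run | 4.8 | 0.0658 |
| Thursday's run | 7.5 | 0.0624 |
| Thursday's run | 12 | 0.0574 |
| Thursday's run | 19 | 0.0489 |
| Thursday's run | 30 | 0.0397 |
| Thursday's run | 47 | 0.0285 |
| Thursday's run | 75 | 0.0171 |
| Sunday's run | 3.0 | 0.1045 |
| Sunday's run | 4.8 | 0.0968 |
| Sunday's run | 7.5 | 0.0860 |
| Sunday's run | 12 | 0.0695 |
| Sunday's run | 19 | 0.0506 |
| Sunday's run | 30 | 0.0324 |
| Sunday's run | 47 | 0.0196 |
| Sunday's run | 75 | 0.0141 |
| Saturday's run | 3.0 | 0.3517 |
| Saturday's run | 4.8 | 0.3474 |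
| Saturday's run | 7.5 | 0.3391 |
| Saturday's run | 12 | 0.3273 |
| Saturday's run | 19 | 0.3087 |
| Saturday's run | 30 | 0.2810 |
| Saturday's run | 47 | 0.2397 |
| Saturday's run | 75 | 0.1792 |

(readings scatter by 4 × 10⁻⁴ M)

- Overall: Z -> L, with Q as catalyst.
- Constant volume, constant temperature.
- What is held in complexes is read along with the free species.
- An order is taken over about fifteen percent of the charge, up and down.

* the exponent of [Q] in the starting rate at the charge of the Wednesday's run (at the point where two percent of the Z have become L)
* the exponent of [Z] in the starting rate at the charge of the Wednesday's run (at the point where two percent of the Z have become L) (one fixed amount of L, the same in the runs compared)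
* Z in the Monday's run at 75 min, as a share of the Z charged

If the catalyst stands free of Z, the rate follows cZ, with order one; if Z holds the catalyst up throughout, the rate ignores cZ, with order 0. Wednesday's and Saturday's runs share one cQ and differ in charged Z by a factor of 3.00, so these two extremes put the ratio of their rates at that factor or at 1.

I took the slope between the readings at 3.0 min and 12 min. It was 0.00161 M min⁻¹ in Wednesday's run, around a mean cZ of 0.107 M, and 0.00271 M min⁻¹ in Saturday's run, around 0.340 M. Their ratio, 1.68, lay below the first extreme and above the second, so the real flask stands between them.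

A curve joining the extremes makes the rate proportional to cZ/(K + cZ), which is saturation kinetics. Solved for these two slopes, it gave a reading of 0.155 M for K, the turning level, the cZ at which the order in Z has come down to 0.5. The order is K/(K + cZ), which at Wednesday's charge made 0.563. Monday's charge repeats Saturday's, so I took Saturday's reading at 75 min as Monday's share of the charge, 49.8%.

The forecast gave 0.5 for the order in Z, below my 0.563, and 49.8% for Monday's share, the same as mine. For the order in Q it gave 0.93: “The Q order is therefore slightly below 1”.

    Q + Z ⇌ QZ, settled at all times (15.40 L mol⁻¹)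
    QZ ⇌ L + Q (1.182 min⁻¹, 2.106 L mol⁻¹ min⁻¹)
    2 Q ⇌ Q2, settled at all times (268.0 L mol⁻¹)
    Q + Oz → Dz

Wednesday's order in Z came to 0.54 against the 0.563 from K, and Monday's share to 49.8%. Thursday's run did not enter K; with 0.155 M the curve gives, at the two charges, Thursday's rate over Wednesday's as 0.727, and the rates of the two runs at one fixed amount of L give 0.728. The order in Q parted, at 1.1 against the forecast's 0.93. In Wednesday's run Oz took 7.53 × 10⁻⁴ M of the 0.00360 M of Q at once, and without that loss to Dz the order there falls to 0.85.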